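**The invariant.** By the proposed steps, one reagent spent gives one intermediate, then one target, then one over-reaction product, so the sum of those three equals the reagent spent. The south flask, charged with 0.50 equiv of reagent, the limiting reagent, therefore has a ceiling of 50.0 % of the solid substrate charged.

| flask | solid substrate | reagent | remark | time |
|---|---|---|---|---|
| south | 0.19 M | 0.50 equiv | the very flask that is asked about, followed so far |  |
| south-east | 0.19 M | 1 equiv | run made earlier |  |
| flask | 0.19 M | 0.500 equiv |  | 20 h |

- south (time / h: target / %): 0.833: 20; 1.33: 33; 2.00: 40; 3.00: 40; 5.00: 39; 8.00: 37
- south-east (time / h: target / %): 0.833: 21; 1.33: 50; 2.00: 68; 3.00: 78; 5.00: 75; 8.00: 60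

(each reading ± 2 percentage points)

- solid substrate is a solid; its amount is given per volume of the solution
- steps that have been proposed: starting material + reagent -> intermediate + by-product; intermediate -> target; target -> over-reaction product; starting material + by-product -> side product; solid substrate <-> starting material
- at the start none of the solid substrate is in solution

* time, not beyond 20 h, at which the flask holds most target
* the amount of target, in percent of the solid substrate charged, at that time

**First estimate.** Let C be peak target as a share of the ceiling. The south-east run reads highest at 3.00 h, with 78 %, so C starts at 78.0 %, and the south flask gets 39.0 %.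

**Weak link.** That C rests on one south-east reading with a scatter of 2 percentage points. Going round once more, I put the first answer beside the two highest south readings, 40 % and 40 %, whose mean 40.0 % is 80.0 % of the ceiling. The mean of the two shares gives C = 79.0 %, the share of the reagent ceiling standing as target at the peak. I commit to 39.5 % at 3.00 h, the later of two tied south readings, the time of the highest south-east reading.

**The forecast.** It gives 40.5 % at 2.5 h, earlier than my time, on the ground “That fits the reagent running out”.

**The result.** The south flask gives 43.2 % at 3.00 h, later than the forecast's time.

    starting material + reagent → intermediate + by-product (k = 0.180 M⁻¹ s⁻¹)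
    intermediate → target (k = 3.70 × 10⁻⁴ s⁻¹)
    target → over-reaction product (k = 1.60 × 10⁻⁵ s⁻¹)
    starting material + by-product → side product (k = 0.0140 M⁻¹ s⁻¹)
    solid substrate ⇌ starting material, rate k5*(cs5 - [starting material]) while solid is left; crystals form when [starting material] > cs5 (solubility = 12.0 mM, k = 0.00390 s⁻¹)

Its capture is 86.4 %, against my C of 79.0 %. At that time reagent stands at 0 % of its charge, and target, intermediate 1.87 % and over-reaction product 4.94 % add up to 50.0 %, the ceiling.

**Second flask.** The neighbour with 0.300 equiv of reagent has a ceiling of 30.0 %, so C gives 23.7 %. Its computed best is 26.0 %.

The numbers in the tables were computed with constants of no real substance; the scatter is artificial.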